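**Retrosynthetic overview**
- Target ⇒ its des-hydroxy resorcinol aldehyde: the last bond made is the aryl C5'–O bond, by oxygen transfer to the only free activated ring carbon of the bis(phenoxide) (key step, new).
- Resorcinol aldehyde ⇒ 2,6-dihydroxybenzaldehyde + a C15 allylic bromide acid: aryl–CH2 bond by C-allylation of the resorcinolate dianion.
- C15 acid ⇒ (2E,6E)-farnesyl acetate: terminal allylic C–H oxidation (a second C–O bond), oxidation to the tiglic-type acid, then Ru-catalysed asymmetric hydrogenation sets C2 (S).
- No ring is formed; the benzene ring is bought intact and is never protected.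

Assumption: Ru(OAc)2[(S)-H8-BINAP] gives the 2S acid from the (E)-2-methyl-2-enoic acid, the sense it shows with tiglic acid.

**Step 1**
Reactants: 1 (2E,6E)-farnesyl acetate
Product: 2 (2E,6E,10E)-12-hydroxy-3,7,11-trimethyldodeca-2,6,10-trien-1-yl acetate
Conditions: SeO2 (0.3 equiv), t-BuOOH (70% aq, 3 equiv), salicylic acid (0.1 equiv), CH2Cl2, 0 °C → rt
Reagents that add atoms: tert-butyl hydroperoxide, CC(C)(C)OO (net source of the new O, relayed by catalytic SeO2, O=[Se]=O)
Why: Riley allylic oxidation (ene reaction, then [2,3]-sigmatropic shift) attacks the (E)-methyl of the terminal, most electron-rich alkene and gives the E allylic alcohol, the 2,3-alkene being deactivated by the acetate.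

**Step 2**
Reactants: 2 (2E,6E,10E)-12-hydroxy-3,7,11-trimethyldodeca-2,6,10-trien-1-yl acetate
Product: 4 (2E,6E,10E)-12-acetoxy-2,6,10-trimethyldodeca-2,6,10-trienoic acid, via enal 3 (not isolated)
Conditions: TEMPO (0.1 equiv), PhI(OAc)2 (1.1 equiv), CH2Cl2, rt; then t-BuOH/H2O, 2-methyl-2-butene, NaH2PO4, NaClO2, 0 °C → rt
Reagents that add atoms: sodium chlorite, [Na+].[O-]Cl=O
Why: TEMPO/PhI(OAc)2 oxidation stops at the conjugated aldehyde and the Pinnick oxidation in the same flask takes it to the acid, with 2-methyl-2-butene scavenging HOCl so that the alkenes and the E geometry are untouched.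

**Step 3**
Reactants: 4 (2E,6E,10E)-12-acetoxy-2,6,10-trimethyldodeca-2,6,10-trienoic acid
Product: 5 (2S,6E,10E)-12-acetoxy-2,6,10-trimethyldodeca-6,10-dienoic acid
Conditions: Ru(OAc)2[(S)-H8-BINAP] (1 mol %), H2 (4 atm), MeOH, 20 °C
Reagents that add atoms: none
Why: Noyori-type carboxylate-directed asymmetric hydrogenation reduces only the alkene conjugated to the Ru-bound carboxylate and delivers H to one enantioface to set C2 as S; the acetate keeps the 10,11-alkene from hydroxyl-directed reduction.

**Step 4**
Reactants: 5 (2S,6E,10E)-12-acetoxy-2,6,10-trimethyldodeca-6,10-dienoic acid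
Product: 6 (2S,6E,10E)-12-hydroxy-2,6,10-trimethyldodeca-6,10-dienoic acid
Conditions: LiOH·H2O (3 equiv), THF/H2O 3:1, rt; 1 M HCl to pH 3
Reagents that add atoms: none
Why: Ester saponification frees the allylic alcohol, and the α-stereocentre is safe because a carboxylate is not enolised by hydroxide.

**Step 5**
Reactants: 6 (2S,6E,10E)-12-hydroxy-2,6,10-trimethyldodeca-6,10-dienoic acid; 7 2,6-dihydroxybenzaldehyde
Product: 9 (2S,6E,10E)-12-(3-formyl-2,4-dihydroxyphenyl)-2,6,10-trimethyldodeca-6,10-dienoic acid, via allylic bromide 8 (not isolated)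
Conditions: PBr3 (0.4 equiv), Et2O, −10 °C; then the ether solution added to 7 (3 equiv) in 10% aq KOH, 0 °C → rt; 1 M HCl to pH 3
Reagents that add atoms: phosphorus tribromide, BrP(Br)Br (its Br sits in 8 only and leaves again in the alkylation)
Why: PBr3 gives the primary allylic bromide with retention of the E alkene, and phenoxide C-allylation of the ambident resorcinolate dianion in water (oxygen shielded by hydrogen bonding) attacks through C3, the only open ortho/para carbon, by SN2 without touching C2 of the chain.

**Step 6**
Reactants: 9 (2S,6E,10E)-12-(3-formyl-2,4-dihydroxyphenyl)-2,6,10-trimethyldodeca-6,10-dienoic acid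
Product: 10 (2S,6E,10E)-12-(3-formyl-2,4,5-trihydroxyphenyl)-2,6,10-trimethyldodeca-6,10-dienoic acid (CNP0180353.1)
Conditions: KOt-Bu (3.1 equiv), THF/DMF 4:1, −30 °C, Ar; (+)-(camphorsulfonyl)oxaziridine (1.05 equiv), −30 → 0 °C; degassed 1 M HCl
Reagents that add atoms: (+)-(camphorsulfonyl)oxaziridine, CC1(C)[C@@H]2CC[C@]13CS(=O)(=O)N4O[C@@]34C2
Why: Proposed new method: the bis(phenoxide) of 9 is an aromatic dienolate whose only unsubstituted nucleophilic carbon (C5', ortho to one O− and para to the other) attacks the electrophilic oxygen of the N-sulfonyloxaziridine (SN2 at oxygen), the hindered sulfonimine leaves and the 4-oxidocyclohexadienone re-aromatises by proton shift to the hydroxyquinol, while isolated alkenes, the vinylogous-carboxylate aldehyde and the carboxylate are inert to this reagent; the closest known reaction types are the Davis enolate α-hydroxylation, the hydroxylative dearomatisation of naphtholates with oxaziridines and the Elbs persulfate para-hydroxylation of phenoxides, none of them shown as a rearomatising C–H hydroxylation of a free formyl-resorcinol.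

**Compound list**
1 | (2E,6E)-farnesyl acetate, (2E,6E)-3,7,11-trimethyldodeca-2,6,10-trien-1-yl acetate | C/C(=C\COC(C)=O)CC/C=C(\C)CCC=C(C)C | starting material
2 | (2E,6E,10E)-12-hydroxy-3,7,11-trimethyldodeca-2,6,10-trien-1-yl acetate | C/C(=C\COC(C)=O)CC/C=C(\C)CC/C=C(\C)CO | intermediate
3 | (2E,6E,10E)-3,7,11-trimethyl-12-oxododeca-2,6,10-trien-1-yl acetate | C/C(=C\COC(C)=O)CC/C=C(\C)CC/C=C(\C)C=O | intermediate
4 | (2E,6E,10E)-12-acetoxy-2,6,10-trimethyldodeca-2,6,10-trienoic acid | C/C(=C\COC(C)=O)CC/C=C(\C)CC/C=C(\C)C(=O)O | intermediate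
5 | (2S,6E,10E)-12-acetoxy-2,6,10-trimethyldodeca-6,10-dienoic acid | C/C(=C\COC(C)=O)CC/C=C(\C)CCC[C@H](C)C(=O)O | intermediate
6 | (2S,6E,10E)-12-hydroxy-2,6,10-trimethyldodeca-6,10-dienoic acid | C/C(=C\CO)CC/C=C(\C)CCC[C@H](C)C(=O)O | intermediate
7 | 2,6-dihydroxybenzaldehyde | O=Cc1c(O)cccc1O | starting material
8 | (2S,6E,10E)-12-bromo-2,6,10-trimethyldodeca-6,10-dienoic acid | C/C(=C\CBr)CC/C=C(\C)CCC[C@H](C)C(=O)O | intermediate
9 | (2S,6E,10E)-12-(3-formyl-2,4-dihydroxyphenyl)-2,6,10-trimethyldodeca-6,10-dienoic acid | C/C(=C\Cc1ccc(O)c(C=O)c1O)CC/C=C(\C)CCC[C@H](C)C(=O)O | intermediate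
10 | (2S,6E,10E)-12-(3-formyl-2,4,5-trihydroxyphenyl)-2,6,10-trimethyldodeca-6,10-dienoic acid | C/C(=C\Cc1cc(O)c(O)c(C=O)c1O)CC/C=C(\C)CCC[C@H](C)C(=O)O | target

**Step count and risks**
Total steps: 6. Longest linear sequence: 6 (1 → 10).

Step 6, the proposed hydroxylation, is the most likely to fail. Oxygen transfer could go to the substituted ring carbons (C1' or C3') and give dearomatised quinols or loss of the formyl group, the electron-rich product could be oxidised further, or the phenoxide may simply be too sluggish towards the oxaziridine. The fallback is known chemistry and sets out from 9: Elbs persulfate oxidation (K2S2O8, aqueous NaOH, 10 °C, N2) puts a sulfate para to the C2'-phenoxide and gives (2S,6E,10E)-12-[3-formyl-2,4-dihydroxy-5-(sulfooxy)phenyl]-2,6,10-trimethyldodeca-6,10-dienoic acid F1. Its sulfate ester is then cleaved under conditions the polyene tolerates (arylsulfatase, pH 5 buffer, 37 °C, or dilute HCl in THF at 40 °C), and the route is rejoined at 10.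

Step 5 is next. O-allylation, double alkylation, and hydrolysis or self-esterification of bromide 8 compete with the wanted C-allylation, and a modest yield is expected even when it works. The fallback sets out from 6 and 7 and avoids both the bromide and the basic medium: a dehydrative Friedel–Crafts ortho-allylation of the resorcinol with the allylic alcohol on acidic alumina (or with BF3·OEt2 in dioxane) in warm 1,2-dichloroethane, the way geranyl resorcinols are made. It comes back at 9 and makes no new compound (F0).

Step 3 is the third. Chemoselectivity is secure, but the enantiomeric excess on this long-chain tiglic-acid homologue may fall short. The fallback sets out from 5 of insufficient purity and replaces asymmetric catalysis by an enzymatic kinetic resolution: Candida rugosa lipase with octan-1-ol in cyclohexane esterifies the 2S acid preferentially and gives octyl (2S,6E,10E)-12-acetoxy-2,6,10-trimethyldodeca-6,10-dienoate F2, while the unreacted 2R-enriched acid is washed out with aqueous NaHCO3. Saponification of F2 with LiOH in THF/H2O cleaves both esters and the route is rejoined at 6.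

**Further compounds**
F1 | step 6 | (2S,6E,10E)-12-[3-formyl-2,4-dihydroxy-5-(sulfooxy)phenyl]-2,6,10-trimethyldodeca-6,10-dienoic acid | C/C(=C\Cc1cc(OS(=O)(=O)O)c(O)c(C=O)c1O)CC/C=C(\C)CCC[C@H](C)C(=O)O
F0 | step 5 | none | none
F2 | step 3 | octyl (2S,6E,10E)-12-acetoxy-2,6,10-trimethyldodeca-6,10-dienoate | C/C(=C\COC(C)=O)CC/C=C(\C)CCC[C@H](C)C(=O)OCCCCCCCC
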